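(The earlier runs and the new flask come from a simulation with constants of no real substance; scatter was added.)

The elm flask cannot hold its charge in the two species measured: at 8.00 min the target and the starting material together read 38.0%, so 62.0% stands as something unmeasured.

| flask | starting material | catalyst | temperature | remark | time |
|---|---|---|---|---|---|
| elm | 0.15 M | 75 µM | 25 °C | the very flask that is asked about, followed so far |  |
| ash | 0.15 M | 38 µM | 10 °C | run made earlier |  |
| flask | 0.15 M | 75 µM | 25 °C |  | 8.0 min |

| run | time / min | target / % | starting material / % |
|---|---|---|---|
| elm | 1.00 | 22 | 28 |
| elm | 3.00 | 25 | 13 |
| elm | 5.00 | 23 | 9 |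
| elm | 8.00 | 24 | 14 |
| ash | 2.00 | 9 | 34 |
| ash | 4.00 | 10 | 15 |
| ash | 6.00 | 9 | 13 |
| ash | 8.00 | 11 | 8 |

(each reading ± 2 percentage points)

- east: at 8.0 min raise the temperature by 25 K, then wait 2.5 min
- south-east: at 8.0 min take out 90% of the target then present, then wait 2.5 min
- north: at 8.0 min add catalyst, 100% of the amount charged, then wait 2.5 min
- north-west: change nothing and wait 2.5 min more

- target, in percent of the starting material first charged, at 8.0 min
- which option adds most target ("none" when 2 percentage points or less is all one gets) (east / south-east / north / north-west / none)
- target present, with what was taken out counted in, in percent of the starting material first charged, after east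
- target present, with what was taken out counted in, in percent of the starting material first charged, after north

- what is taken out of target is counted as made
- additions bring no volume worth counting

In slow motion, elm begins quickly: by 1.00 min the starting material reads 28%, the target 22% and the unmeasured part 50.0%. By 3.00 min the target reads 25% and the starting material 13%. From there to 8.00 min, no trend stands above the scatter of 2 percentage points. In the ash run, with 38 µM of catalyst at 10 °C, the target levels off too, reading 9% to 11%, while the starting material goes on from 15% at 4.00 min to 8% at 8.00 min. This reckoning reads both target plateaus as thermodynamic rather than kinetic control.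

So follow one molecule that has left the starting material and ask where it stands on the plateau. The target odds are the amount standing as target divided by the amount standing as unmeasured. Averaging the last three readings of each run gives:

elm: [target] 24.0%, [starting material] 12.0%, odds 0.375

ash: odds 0.128

factor over 15.0 K: 2.93

The ash run differs from elm in catalyst as well, but this reckoning takes the factor as due to temperature and lets it grow geometrically. East then gives:

odds after east: 2.24

target after east: 60.9%

This assumes that 2.5 min is enough, as 3.00 min was enough for elm at the lower temperature. South-east, with full refilling at unchanged odds, gains 16 points, less than east's 37 points. North adds catalyst to a flat plateau, so the target stays near 24.0%, which is also the reckoned value now.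

The forecast, reading “a fast, endothermic equilibrium”, gave 24% now, east as the choice, 25% after north and 46% after east, which is lower than the 60.9% reckoned here.

The elm flask gives 25.4% at 8.0 min. East adds most, 40 points, against 13 points for south-east, and ends at 65.4%; north ends at 26.1%. At 8.00 min the unmeasured part of elm stands as 51.4% isomer of the product A and 12.7% isomer of the product B. Put to use with the 10% of starting material left in elm at that time, the odds of 0.375 read from the plateau reckon the target at 24.5%.

    starting material + catalyst ⇌ target + catalyst, rate k1*[starting material]*[catalyst] forward; the back reaction follows from the equilibrium constant (K = 2.53, k = 115 M⁻¹ s⁻¹, Ea = 42.0 kJ mol⁻¹, ΔH = 28.0 kJ mol⁻¹)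
    target + catalyst ⇌ isomer of the product A + catalyst, rate k2*[catalyst]*[target] forward; the back reaction follows from the equilibrium constant (K = 1.90, k = 22.4 M⁻¹ s⁻¹, Ea = 45.0 kJ mol⁻¹, ΔH = −57.0 kJ mol⁻¹)
    isomer of the product A + catalyst ⇌ starting material + catalyst, rate k3*[catalyst]*[isomer of the product A] forward; the back reaction follows from the equilibrium constant (k = 44.4 M⁻¹ s⁻¹, Ea = 36.0 kJ mol⁻¹)
    target + catalyst ⇌ isomer of the product B + catalyst, rate k4*[catalyst]*[target] forward; the back reaction follows from the equilibrium constant (K = 0.506, k = 118 M⁻¹ s⁻¹, Ea = 35.0 kJ mol⁻¹, ΔH = −82.0 kJ mol⁻¹)
    (constants at 25 °C)

The same flask run at 40 °C lies one equal step above elm, so this reckoning puts the odds at 1.10 and the target at 46.0%. The computed flask gives 50.9%.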